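Epsilon could not hold more double product than its reagent allowed. Each first product takes one reagent, a double product two and a tris adduct three, so I named the surplus, the reagent charged minus the substrate charged as a share of the substrate, which in epsilon is 20.0%. Double product plus twice the tris adduct plus reagent left, minus substrate left, must equal it.

common to all: substrate 0.0010 M
- south: reagent 1.5 mM; run made earlier
- east: reagent 4.8 mM; run made earlier
- epsilon: reagent 1.20 mM; time 6.0 min
- eta: reagent 4.00 mM; time 6.0 min

| run | time / min | double product / % | first product / % | substrate / % |
|---|---|---|---|---|
| south | 0.250 | 3 | 70 | 27 |
| south | 0.833 | 8 | 84 | 6 |
| south | 1.33 | 8 | 83 | 3 |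
| south | 2.00 | 11 | 80 | 0 |
| south | 3.00 | 18 | 78 | 1 |
| east | 0.250 | 11 | 78 | 0 |
| east | 0.833 | 14 | 46 | 0 |
| east | 1.33 | 23 | 26 | 0 |
| east | 2.00 | 29 | 1 | 0 |
| east | 3.00 | 29 | 0 | 0 |

(readings scatter by 1.5 percentage points)

- which of these holds the largest part of the substrate at the end of epsilon (double product / first product / substrate / tris adduct)
- which of these holds the largest part of the substrate at the end of eta (double product / first product / substrate / tris adduct)
- how much double product is there at the end of epsilon, in percent of the substrate charged

- the numbers in the tables scatter by 1.5 percentage points (one standard deviation)
- a reading or a percentage of first product counts all its forms, free or not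

That gave my upper bound: about 20.0% of double product, plus whatever substrate remained. For the lower end I divided the rate of double product by the rate of substrate loss. Reagent and time cancel in that ratio for these two steps, each taking one reagent, so at equal substrate charge I assumed, as an estimate and not a bound, that epsilon would run near south's path of double product against substrate. South read 8% of double product at 6% of substrate, and at that point the balance, with tris adduct set aside, leaves epsilon about 0.180 mM of reagent. Taking the pace from south's first reading, with reagent held at that level, I reckoned that epsilon should arrive there in about 4.48 min, sooner than its 6.0 min. My working bracket was therefore about 8% to 20.0%, and I expected first product to lead epsilon with about 68.0% or more. Eta's surplus of 300% pays for tris adduct, which took the missing 71.0% at the end of east, so I expected it to lead.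

The forecast named first product and tris adduct and put double product at 13% (10% to 17%), inside my bracket, noting that “double product cannot exceed about 20%”. Epsilon gave 83.0% of first product and 15.2% of double product; eta gave 60.5% of tris adduct.

    substrate + reagent → first product (k = 90.0 L mol⁻¹ s⁻¹)
    reagent + first product → double product (k = 190 L mol⁻¹ s⁻¹)
    reagent + double product ⇌ tris adduct (K = 1100 L mol⁻¹, k = 51.0 L mol⁻¹ s⁻¹)
    crystals ⇌ first product, rate k4*(cs4 - [first product]) while solid is left; crystals form when [first product] > cs4 (solubility = 0.0150 mM, k = 8.00 s⁻¹)

In epsilon, half the substrate step's turnover was done by 0.144 min, while at 0.144 min reagent's half-life by the step to double product was 3.3 min. Double product then crept to 20.3% by 60.0 min, level with the surplus.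

A neighbour of epsilon charged with 7.2 × 10⁻⁴ M of reagent has a surplus of −28.0%, making reagent the limiting reagent, so once it is spent substrate left should exceed double product by that margin. The flask held 0% of its reagent, 32.1% of substrate and 4.10% of double product, a difference of 28 percentage points.

The data are simulated with made-up constants; scatter was added.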